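**Retrosynthetic overview**
1. Endgame: MOM removal; the isobutyryl and formyl groups come from two MOM-directed ortho-lithiations of a tris-MOM arene; the isopropenyl group comes from a C7 ketone (nitrile, methyl ketone, Wittig).
2. Ring B (C5–C10) is closed last: acetonyl Wittig on a C9 aldehyde, hydrogenation, Robinson-type aldol onto the C5 ketone; 4α-OH and 5α-H follow from α-epoxidation of the deconjugated C4=C5 alkene, β-elimination and OH-directed hydrogenation.
3. Key disconnection: the benzylic CH2–aryl bond, made by palladium-catalysed C–C cleavage/arylation of a carvone-derived cyclobutanol (a bicyclo[3.1.1]hept-2-en-1-ol) with 2-bromo-1,3,5-tris(methoxymethoxy)benzene; the four-membered ring is cut and the ring A cyclohexenone appears.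
4. Enabling feature: ring A (C1, C2, C3, C4, C5, C10) plus the benzylic carbon is a hidden (S)-carvone (benzylic CH2 = carvone C6, C1 = C5, quaternary C10 with its methyl and C9 = the isopropenyl group, C4 methyl = ring methyl, C5 = carbonyl carbon); the benzylic carbon lies γ to C5, so CH2–C1–C10–C5 can be the four-membered ring of a cyclobutanol whose C5–CH2 bond is cut.
5. Ring order: ring A from carvone (cyclobutanol built, then cut), arene attached in the key step, ring B last.

Key step: step 6

Numbering remark: eudesmane numbering of the target is used for ring A and decalin intermediates (C1 bears the arylmethyl group, C4 the carbinol methyl, C5/C10 are the fusion carbons, C7 bears isopropenyl); Ar* = 2,4,6-tris(methoxymethoxy)phenyl.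
Assumption: the radical closure in step 4 gives the cyclobutanol diastereomer with CH2OH on the face of C6 turned toward the C2=C3 bridge (methyl toward the CH2 bridge); this is what places the arylmethyl group and the C10 methyl cis after step 6.

**Step 1**
Reactants: 1 phloroglucinol
Product: 2 1,3,5-tris(methoxymethoxy)benzene
Conditions: NaH, MOMCl, DMF, 0 → 23 °C
Reagents that add atoms: chloromethyl methyl ether, COCCl
Why: Williamson-type O-alkylation of the tris-phenoxide gives base-stable MOM ethers that later direct ortho-lithiation and are removable with mild acid.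

**Step 2**
Reactants: 2 1,3,5-tris(methoxymethoxy)benzene
Product: 3 2-bromo-1,3,5-tris(methoxymethoxy)benzene
Conditions: NBS (1.0 equiv), DCM, 0 °C
Reagents that add atoms: N-bromosuccinimide, BrN1C(=O)CCC1=O
Why: Electrophilic aromatic bromination of the strongly activated ring, whose three free positions are equivalent, should stop at the mono-bromide with one equivalent of NBS.

**Step 3**
Reactants: 4 (S)-(+)-carvone
Product: 5 (5S)-2-methyl-5-(2-methyloxiran-2-yl)cyclohex-2-en-1-one (mixture of epimers at the epoxide carbon)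
Conditions: mCPBA, DCM, 0 °C
Reagents that add atoms: 3-chloroperbenzoic acid, OOC(=O)c1cccc(Cl)c1
Why: Prilezhaev epoxidation takes the electron-rich 1,1-disubstituted alkene and leaves the electron-poor enone; the new stereocenter is formed unselectively and is erased in step 4.

**Step 4**
Reactants: 5 carvone 8,9-epoxide
Product: 6 (1R,5S,6R)-6-(hydroxymethyl)-2,6-dimethylbicyclo[3.1.1]hept-2-en-1-ol
Conditions: Cp2TiCl2 (2.5 equiv), Zn dust, THF, 23 °C; aq. NaH2PO4
Reagents that add atoms: none
Why: Reductive epoxide opening by Cp2TiCl (trivalent titanium) gives the tertiary radical, which closes 4-exo-trig onto the titanium-activated ketone carbon (a known two-step remodelling of carvone); the bridgehead carbinol is fixed by the C5 stereocenter, and C6 is set in the closure with the titanium-alkoxide arm turned toward the alkene bridge, away from the titanium-bound ketyl oxygen.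

**Step 5**
Reactants: 6 cyclobutanol diol
Product: 7 (1R,5S,6R)-6-{[(tert-butyldimethylsilyl)oxy]methyl}-2,6-dimethylbicyclo[3.1.1]hept-2-en-1-ol
Conditions: TBSCl, imidazole, DCM, 0 °C
Reagents that add atoms: tert-butyldimethylsilyl chloride, CC(C)(C)[Si](C)(C)Cl
Why: Selective silylation of the primary hydroxyl (the bridgehead tertiary alcohol is too hindered) masks the only alcohol that could be oxidized by arylpalladium in step 6.

**Step 6**
Reactants: 7 silyl-protected cyclobutanol; 3 2-bromo-1,3,5-tris(methoxymethoxy)benzene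
Product: 8 (5S,6R)-6-{[(tert-butyldimethylsilyl)oxy]methyl}-2,6-dimethyl-5-[2,4,6-tris(methoxymethoxy)benzyl]cyclohex-2-en-1-one (ring A enone; Ar*CH2 cis to the C6 methyl)
Conditions: Pd(OAc)2 (10 mol %), XPhos (20 mol %), Cs2CO3 (2 equiv), toluene, 90 °C
Reagents that add atoms: none
Why: Oxidative addition of 3 to zerovalent palladium, exchange of bromide for the caesium cyclobutanolate of 7 and strain-driven β-carbon elimination of the C1–C7 bond give a primary alkyl(aryl)palladium species that reductively eliminates to form the CH2–aryl bond, while the bridgehead carbinol becomes the C5 enone carbonyl. The closest known reaction type is the palladium-catalysed arylative ring opening of tertiary cyclobutanols with aryl bromides, which has been applied to carvone-derived bicyclo[3.1.1]heptenols. No ring is closed: the four-membered ring is opened and the ring A cyclohexenone is unveiled. No stereocenter is made; C1 (carvone C5) and the quaternary C10 (from step 4) are not touched by the bond that breaks and are carried over unchanged, which is why the arylmethyl group and the C10 methyl end up cis. Two selectivities are needed: cleavage of the bond to the CH2 bridge and not the bond to the quaternary bridge, secured because β-carbon elimination places palladium on the less substituted carbon, and reductive elimination ahead of β-hydride elimination at C1, secured by the bulky electron-rich biaryl phosphine and the two ortho substituents of the aryl group.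

**Step 7**
Reactants: 8 silyl ether enone
Product: 9 (5S,6R)-6-(hydroxymethyl)-2,6-dimethyl-5-[2,4,6-tris(methoxymethoxy)benzyl]cyclohex-2-en-1-one
Conditions: TBAF, AcOH, THF, 0 °C
Reagents that add atoms: none
Why: Fluoride desilylation, buffered with acetic acid so that the β-hydroxy ketone does not lose formaldehyde by retro-aldol cleavage.

**Step 8**
Reactants: 9 hydroxymethyl enone
Product: 11 (5S,6R)-2,6-dimethyl-6-[(1E)-3-oxobut-1-en-1-yl]-5-[2,4,6-tris(methoxymethoxy)benzyl]cyclohex-2-en-1-one, via keto aldehyde 10 (not isolated)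
Conditions: DMP, NaHCO3, DCM, 0 °C; then Ph3P=CHC(O)CH3, 40 °C
Reagents that add atoms: 1-(triphenylphosphoranylidene)propan-2-one, CC(=O)C=P(c1ccccc1)(c1ccccc1)c1ccccc1
Why: Dess–Martin oxidation followed in the same flask by Wittig olefination with a stabilized ylide, which reacts only with the aldehyde and gives the (E)-enone; the sensitive β-keto aldehyde is not isolated.

**Step 9**
Reactants: 11 bis-enone
Product: 12 2,6-dimethyl-6-(3-oxobutyl)-5-[2,4,6-tris(methoxymethoxy)benzyl]cyclohexan-1-one (C5 and C6 as in 9; mixture at C2, the future C4)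
Conditions: H2 (1 atm), 10% Pd/C, EtOAc, 23 °C
Reagents that add atoms: none
Why: Heterogeneous hydrogenation saturates both enone C=C bonds; the new C4 stereocenter is formed unselectively and becomes sp2 again in step 11.

**Step 10**
Reactants: 12 1,5-diketone
Product: 13 1β-(Ar*CH2)-11,12,13-trinoreudesm-5-en-7-one (mixture at C4)
Conditions: NaOMe, MeOH, reflux
Reagents that add atoms: none
Why: Robinson-type intramolecular aldol condensation of the methyl ketone onto the C5 ketone closes ring B (six-membered, exo attack on the carbonyl) and dehydrates to the conjugated enone, as in annulations of 2,6-dimethyl-2-(3-oxobutyl)cyclohexanones.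

**Step 11**
Reactants: 13 ring B enone
Product: 16 4α-hydroxy-1β-(Ar*CH2)-11,12,13-trinoreudesm-5-en-7-one, via β,γ-enone 14 (not isolated), via epoxy ketone 15 (not isolated)
Conditions: KOt-Bu, t-BuOH, 23 °C (argon), then cold aq. AcOH; crude: mCPBA, DCM, 0 °C; then Et3N (cat.), 23 °C
Reagents that add atoms: 3-chloroperbenzoic acid, OOC(=O)c1cccc(Cl)c1
Why: Kinetic α-protonation of the extended potassium dienolate moves the double bond to C4=C5 (classical enone deconjugation), the peracid epoxidizes this tetrasubstituted alkene from the α face anti to the C10 methyl on the neighbouring carbon, and E1cB opening of the β,γ-epoxy ketone (C5–O cleavage) leaves the 4α-hydroxyl and restores the enone, so the face of epoxidation sets C4.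

**Step 12**
Reactants: 16 γ-hydroxy enone
Product: 17 4α-hydroxy-1β-(Ar*CH2)-11,12,13-trinor-5α-eudesman-7-one
Conditions: [Ir(cod)(PCy3)(py)]PF6 (10 mol %), H2 (1 atm), DCM, 23 °C
Reagents that add atoms: none
Why: Hydroxyl-directed hydrogenation with the cationic iridium catalyst: the tertiary allylic 4α-OH binds the metal and hydrogen is delivered to C5 from the α face, giving the trans-fused decalin (5α-H).

**Step 13**
Reactants: 17 hydroxy ketone
Product: 18 4α-hydroxy-1β-(Ar*CH2)-12,13-dinor-5α-eudesmane-11-nitrile (mixture at C7)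
Conditions: TosMIC, KOt-Bu, DME, EtOH, 0 → 40 °C
Reagents that add atoms: p-toluenesulfonylmethyl isocyanide, Cc1ccc(cc1)S(=O)(=O)C[N+]#[C-]
Why: Van Leusen reductive cyanation converts the unhindered C7 ketone into the one-carbon-homologated nitrile; the C7 epimer mixture is irrelevant because C7 is equilibrated in step 14.

**Step 14**
Reactants: 18 nitrile
Product: 20 4α-hydroxy-1β-(Ar*CH2)-13-nor-5α-eudesman-11-one (7β-acetyl, 7α-H), via ketimine 19 (not isolated)
Conditions: MeLi (3 equiv), Et2O–THF, 0 → 23 °C; aq. AcOH, 23 °C; then NaOMe (cat.), MeOH, 23 °C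
Reagents that add atoms: methyllithium, [Li]C; water, O
Why: Addition of methyllithium to the nitrile and hydrolysis of the ketimine give the methyl ketone, and base equilibration through the enolate places the acetyl group equatorial (7β), so C7 is set under thermodynamic control.

**Step 15**
Reactants: 20 methyl ketone
Product: 21 1β-(Ar*CH2)-5α-eudesm-11-en-4α-ol (7β-isopropenyl)
Conditions: Ph3PCH3Br, KOt-Bu, THF, 0 → 23 °C
Reagents that add atoms: methyltriphenylphosphonium bromide, C[P+](c1ccccc1)(c1ccccc1)c1ccccc1.[Br-]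
Why: Wittig methylenation of the acetyl group gives the isopropenyl group; an excess of ylide covers the free tertiary alcohol, and the equatorial C7 configuration is the stable one if any enolization occurs.

**Step 16**
Reactants: 21 tris-MOM arene with isopropenyl group
Product: 23 1β-{[3-(1-hydroxy-2-methylpropyl)-2,4,6-tris(methoxymethoxy)phenyl]methyl}-5α-eudesm-11-en-4α-ol (mixture at the new carbinol), via aryllithium 22 (not isolated)
Conditions: n-BuLi (2.2 equiv), THF, 0 °C; i-PrCHO, −78 → 0 °C; aq. NH4Cl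
Reagents that add atoms: isobutyraldehyde, CC(C)C=O
Why: Directed ortho-metalation at a ring C–H flanked by two MOM ethers (the two free positions are equivalent) and addition to the aldehyde; the carbinol stereocenter is formed unselectively and removed in step 18.

**Step 17**
Reactants: 23 benzylic alcohol
Product: 25 1β-{[3-formyl-5-(1-hydroxy-2-methylpropyl)-2,4,6-tris(methoxymethoxy)phenyl]methyl}-5α-eudesm-11-en-4α-ol, via aryllithium 24 (not isolated)
Conditions: n-BuLi (3.3 equiv), TMEDA, THF, 0 °C; DMF, −78 → 23 °C; aq. NH4Cl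
Reagents that add atoms: N,N-dimethylformamide, CN(C)C=O
Why: A second directed ortho-metalation at the last ring C–H (again between two MOM ethers, after deprotonation of both hydroxyls) and formylation with DMF.

**Step 18**
Reactants: 25 hydroxy aldehyde
Product: 26 1β-{[3-formyl-5-isobutyryl-2,4,6-tris(methoxymethoxy)phenyl]methyl}-5α-eudesm-11-en-4α-ol
Conditions: DMP, NaHCO3, DCM, 0 → 23 °C
Reagents that add atoms: none
Why: Dess–Martin oxidation of the secondary benzylic alcohol to the aryl ketone; the tertiary C4 alcohol, the aldehyde and the isopropenyl group are inert.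

**Step 19**
Reactants: 26 tris-MOM ether
Product: 27 target, 1β-[(3-formyl-2,4,6-trihydroxy-5-isobutyrylphenyl)methyl]-5α-eudesm-11-en-4α-ol
Conditions: HCl (1.25 M in MeOH), THF, 23 °C
Reagents that add atoms: none
Why: Acid-catalysed acetal exchange removes the three MOM groups (made easier by hydrogen bonding to the ortho carbonyls) under conditions mild enough for the tertiary alcohol and the isopropenyl group.

**Compound list**
1 | phloroglucinol | Oc1cc(O)cc(O)c1 | starting material
2 | 1,3,5-tris(methoxymethoxy)benzene | COCOc1cc(OCOC)cc(OCOC)c1 | intermediate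
3 | 2-bromo-1,3,5-tris(methoxymethoxy)benzene | COCOc1cc(OCOC)c(Br)c(OCOC)c1 | intermediate
4 | (S)-(+)-carvone | CC1=CC[C@@H](CC1=O)C(C)=C | starting material
5 | (5S)-2-methyl-5-(2-methyloxiran-2-yl)cyclohex-2-en-1-one (epimers at the epoxide carbon) | CC1=CC[C@@H](CC1=O)C2(C)CO2 | intermediate
6 | (1R,5S,6R)-6-(hydroxymethyl)-2,6-dimethylbicyclo[3.1.1]hept-2-en-1-ol | CC1=CC[C@H]2C[C@]1(O)[C@@]2(C)CO | intermediate
7 | (1R,5S,6R)-6-{[(tert-butyldimethylsilyl)oxy]methyl}-2,6-dimethylbicyclo[3.1.1]hept-2-en-1-ol | CC1=CC[C@H]2C[C@]1(O)[C@@]2(C)CO[Si](C)(C)C(C)(C)C | intermediate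
8 | (5S,6R)-6-{[(tert-butyldimethylsilyl)oxy]methyl}-2,6-dimethyl-5-[2,4,6-tris(methoxymethoxy)benzyl]cyclohex-2-en-1-one | CC1=CC[C@@H](Cc2c(OCOC)cc(OCOC)cc2OCOC)[C@](C)(CO[Si](C)(C)C(C)(C)C)C1=O | intermediate
9 | (5S,6R)-6-(hydroxymethyl)-2,6-dimethyl-5-[2,4,6-tris(methoxymethoxy)benzyl]cyclohex-2-en-1-one | CC1=CC[C@@H](Cc2c(OCOC)cc(OCOC)cc2OCOC)[C@](C)(CO)C1=O | intermediate
10 | keto aldehyde: 1,3-dimethyl-2-oxo-6-[2,4,6-tris(methoxymethoxy)benzyl]cyclohex-3-ene-1-carbaldehyde (configuration as in 9) | CC1=CC[C@@H](Cc2c(OCOC)cc(OCOC)cc2OCOC)[C@](C)(C=O)C1=O | intermediate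
11 | 2,6-dimethyl-6-[(1E)-3-oxobut-1-en-1-yl]-5-[2,4,6-tris(methoxymethoxy)benzyl]cyclohex-2-en-1-one (configuration as in 9) | CC1=CC[C@@H](Cc2c(OCOC)cc(OCOC)cc2OCOC)[C@](C)(/C=C/C(C)=O)C1=O | intermediate
12 | 2,6-dimethyl-6-(3-oxobutyl)-5-[2,4,6-tris(methoxymethoxy)benzyl]cyclohexan-1-one (epimers at C2) | CC1CC[C@@H](Cc2c(OCOC)cc(OCOC)cc2OCOC)[C@](C)(CCC(C)=O)C1=O | intermediate
13 | 1β-(Ar*CH2)-11,12,13-trinoreudesm-5-en-7-one (epimers at C4) | CC1CC[C@@H](Cc3c(OCOC)cc(OCOC)cc3OCOC)[C@]2(C)CCC(=O)C=C12 | intermediate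
14 | 1β-(Ar*CH2)-11,12,13-trinoreudesm-4-en-7-one | CC1=C2CC(=O)CC[C@@]2(C)[C@H](Cc3c(OCOC)cc(OCOC)cc3OCOC)CC1 | intermediate
15 | 4α,5α-epoxy-1β-(Ar*CH2)-11,12,13-trinoreudesman-7-one | C[C@@]12CC[C@@H](Cc3c(OCOC)cc(OCOC)cc3OCOC)[C@]4(C)CCC(=O)C[C@@]14O2 | intermediate
16 | 4α-hydroxy-1β-(Ar*CH2)-11,12,13-trinoreudesm-5-en-7-one | C[C@@]1(O)CC[C@@H](Cc3c(OCOC)cc(OCOC)cc3OCOC)[C@]2(C)CCC(=O)C=C12 | intermediate
17 | 4α-hydroxy-1β-(Ar*CH2)-11,12,13-trinor-5α-eudesman-7-one | C[C@@]1(O)CC[C@@H](Cc3c(OCOC)cc(OCOC)cc3OCOC)[C@]2(C)CCC(=O)C[C@@H]12 | intermediate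
18 | 4α-hydroxy-1β-(Ar*CH2)-12,13-dinor-5α-eudesmane-11-nitrile (epimers at C7) | C[C@@]1(O)CC[C@@H](Cc3c(OCOC)cc(OCOC)cc3OCOC)[C@]2(C)CCC(C#N)C[C@@H]12 | intermediate
19 | ketimine: 11-imino-13-nor analogue of 20 (epimers at C7) | C[C@@]1(O)CC[C@@H](Cc3c(OCOC)cc(OCOC)cc3OCOC)[C@]2(C)CCC(C(C)=N)C[C@@H]12 | intermediate
20 | 4α-hydroxy-1β-(Ar*CH2)-13-nor-5α-eudesman-11-one (7β-acetyl) | C[C@@]1(O)CC[C@@H](Cc3c(OCOC)cc(OCOC)cc3OCOC)[C@]2(C)CC[C@@H](C(C)=O)C[C@@H]12 | intermediate
21 | 1β-(Ar*CH2)-5α-eudesm-11-en-4α-ol | C[C@@]1(O)CC[C@@H](Cc3c(OCOC)cc(OCOC)cc3OCOC)[C@]2(C)CC[C@@H](C(C)=C)C[C@@H]12 | intermediate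
22 | aryllithium of 21 (ring carbon between two MOM ethers lithiated; lithium 4-alkoxide) | C[C@@]1(O[Li])CC[C@@H](Cc3c(OCOC)c([Li])c(OCOC)cc3OCOC)[C@]2(C)CC[C@@H](C(C)=C)C[C@@H]12 | intermediate
23 | 1β-{[3-(1-hydroxy-2-methylpropyl)-2,4,6-tris(methoxymethoxy)phenyl]methyl}-5α-eudesm-11-en-4α-ol (carbinol epimers) | C[C@@]1(O)CC[C@@H](Cc3c(OCOC)c(C(O)C(C)C)c(OCOC)cc3OCOC)[C@]2(C)CC[C@@H](C(C)=C)C[C@@H]12 | intermediate
24 | aryllithium of 23 (last ring carbon lithiated; two lithium alkoxides) | C[C@@]1(O[Li])CC[C@@H](Cc3c(OCOC)c(C(O[Li])C(C)C)c(OCOC)c([Li])c3OCOC)[C@]2(C)CC[C@@H](C(C)=C)C[C@@H]12 | intermediate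
25 | 1β-{[3-formyl-5-(1-hydroxy-2-methylpropyl)-2,4,6-tris(methoxymethoxy)phenyl]methyl}-5α-eudesm-11-en-4α-ol | C[C@@]1(O)CC[C@@H](Cc3c(OCOC)c(C(O)C(C)C)c(OCOC)c(C=O)c3OCOC)[C@]2(C)CC[C@@H](C(C)=C)C[C@@H]12 | intermediate
26 | 1β-{[3-formyl-5-isobutyryl-2,4,6-tris(methoxymethoxy)phenyl]methyl}-5α-eudesm-11-en-4α-ol | C[C@@]1(O)CC[C@@H](Cc3c(OCOC)c(C(=O)C(C)C)c(OCOC)c(C=O)c3OCOC)[C@]2(C)CC[C@@H](C(C)=C)C[C@@H]12 | intermediate
27 | 1β-[(3-formyl-2,4,6-trihydroxy-5-isobutyrylphenyl)methyl]-5α-eudesm-11-en-4α-ol (CNP0498016.1) | C=C(C)[C@@H]1CC[C@@]2(C)[C@H](Cc3c(O)c(C=O)c(O)c(C(=O)C(C)C)c3O)CC[C@@](C)(O)[C@@H]2C1 | target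

**Count**
Total steps: 19. Longest linear sequence: 17 (steps 3–19, from (S)-carvone); steps 1–2 make the aryl bromide in parallel.

**Steps most likely to fail**

Step 6. The primary alkylpalladium intermediate may undergo β-hydride elimination at C1 faster than reductive elimination onto the electron-rich, doubly ortho-substituted aryl group, diverting material to an exocyclic alkene and reduced arene.

Step 11. Deconjugation may be incomplete, or the β,γ-enone may slip back into conjugation before the peracid reaches it, and α-face selectivity of the epoxidation may erode. The fallback sets out from 13 and returns at 17, replacing epoxide opening and directed hydrogenation by one syn-hydroboration. The potassium dienolate of 13 (KOt-Bu, THF) is trapped with Ac2O as the dienyl acetate 7-acetoxy-1β-(Ar*CH2)-11,12,13-trinoreudesma-4,6-diene F1. NaBH4 in EtOH–THF cleaves the acetate and at once reduces the kinetically formed β,γ-enone to the homoallylic alcohol 1β-(Ar*CH2)-11,12,13-trinoreudesm-4-en-7-ol F2, which cannot reconjugate. Hydroboration–oxidation (BH3·THF; NaOH, H2O2) should add H and OH syn across C4=C5 from the α face, with boron at the less hindered C4, to give 1β-(Ar*CH2)-11,12,13-trinor-5α-eudesmane-4α,7-diol F3. DMP then oxidizes only the secondary C7 hydroxyl to give 17.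

Step 17. The second C–H metalation has to take place on a substrate that already carries two lithium alkoxides; incomplete lithiation or competing benzylic deprotonation would lower conversion. The fallback sets out from 23 and returns at 25. The last ring position is brominated (NBS, MeCN, −20 °C) to give the aryl bromide 1β-{[3-bromo-5-(1-hydroxy-2-methylpropyl)-2,4,6-tris(methoxymethoxy)phenyl]methyl}-5α-eudesm-11-en-4α-ol F4. After deprotonation of both hydroxyls with n-BuLi, bromine–lithium exchange (t-BuLi, THF, −78 °C) generates the aryllithium without a C–H metalation, and DMF gives 25.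

**Further compounds**
F1 | step 11 | 7-acetoxy-1β-(Ar*CH2)-11,12,13-trinoreudesma-4,6-diene | CC1=C2C=C(OC(C)=O)CC[C@@]2(C)[C@H](Cc3c(OCOC)cc(OCOC)cc3OCOC)CC1
F2 | step 11 | 1β-(Ar*CH2)-11,12,13-trinoreudesm-4-en-7-ol (epimers at C7) | CC1=C2CC(O)CC[C@@]2(C)[C@H](Cc3c(OCOC)cc(OCOC)cc3OCOC)CC1
F3 | step 11 | 1β-(Ar*CH2)-11,12,13-trinor-5α-eudesmane-4α,7-diol (epimers at C7) | C[C@@]1(O)CC[C@@H](Cc3c(OCOC)cc(OCOC)cc3OCOC)[C@]2(C)CCC(O)C[C@@H]12
F4 | step 17 | 1β-{[3-bromo-5-(1-hydroxy-2-methylpropyl)-2,4,6-tris(methoxymethoxy)phenyl]methyl}-5α-eudesm-11-en-4α-ol | C[C@@]1(O)CC[C@@H](Cc3c(OCOC)c(C(O)C(C)C)c(OCOC)c(Br)c3OCOC)[C@]2(C)CC[C@@H](C(C)=C)C[C@@H]12
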